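**Retrosynthetic overview**

1. The target is traced back to its tetrakis(tert-butyldimethylsilyl) ether 15, which is cut at one benzylic C–O bond into benzyl alcohol 13 and benzyl bromide 14, both made from the single arene ester 12.
2. The strategy rests on the substitution pattern of each benzene ring: C4 and C5 carry the vicinal hydroxyls (a two-carbon unit), while C6–H, C1 (benzylic carbon), C2–Br and C3–Br form a contiguous four-carbon unit, so the ring is cut at C3–C4 and C5–C6.
3. Both bonds are formed by an inverse-demand Diels–Alder reaction of tris(trimethylsilyloxy)ethene 7 (arene C4, C5) with ethyl 3,4-dibromo-2-pyrone-5-carboxylate 6 (pyrone C3, C4, C5, C6 become arene C3, C2, C1, C6), followed by loss of CO2 and Me3SiOH.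
4. Pyrone 6 comes from diethyl acetonedicarboxylate 1 and triethyl orthoformate 2 by ethoxymethylenation, acid ring closure to the 4-hydroxy-2-pyrone, C3 bromination and hydroxyl-to-bromine exchange.
5. Ring order: the 2-pyrone ring (step 2), then the benzene ring (step 5); the target has no stereocentre.

Key step: step 5

Assumption: the transient bridged lactone 8 and diene 9 form as stereoisomer mixtures (and 3 as an E/Z mixture) that need no control, because these stereo-elements vanish on aromatisation or ring closure; their SMILES are written without configuration.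

**Route**

Step 1
Reactants: 1 diethyl 1,3-acetonedicarboxylate; 2 triethyl orthoformate
Product: 3 diethyl 2-(ethoxymethylene)-3-oxopentanedioate
Conditions: HC(OEt)3 (1.1 equiv), Ac2O (2.2 equiv), 120 °C, volatiles distilled off
Reagents that add atoms: none
Why: Ethoxymethylenation of an active methylene by an orthoester, driven by acetic anhydride trapping the ethanol, with one equivalent of orthoformate limiting the reaction to one of the two equivalent CH2 groups.

Step 2
Reactants: 3 diethyl 2-(ethoxymethylene)-3-oxopentanedioate
Product: 4 ethyl 4-hydroxy-2-oxo-2H-pyran-5-carboxylate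
Conditions: 2 M aq. HCl, 0 °C to rt, product collected by filtration
Reagents that add atoms: water, O
Why: Acid hydrolysis of the enol ether gives the hydroxymethylene ketone, whose enol oxygen lactonises onto the distal ester (six-membered acyl substitution with loss of ethanol) to a pyran-2,4-dione that rests as the 4-hydroxy-2-pyrone.

Step 3
Reactants: 4 ethyl 4-hydroxy-2-oxo-2H-pyran-5-carboxylate
Product: 5 ethyl 3-bromo-4-hydroxy-2-oxo-2H-pyran-5-carboxylate
Conditions: NBS (1.05 equiv), MeCN, 0 °C to rt
Reagents that add atoms: N-bromosuccinimide, O=C1CCC(=O)N1Br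
Why: Electrophilic bromination of the enol of a 4-hydroxy-2-pyrone takes place at C3, the only nucleophilic ring CH (C6 is an electrophilic enol-ether carbon).

Step 4
Reactants: 5 ethyl 3-bromo-4-hydroxy-2-oxo-2H-pyran-5-carboxylate
Product: 6 ethyl 3,4-dibromo-2-oxo-2H-pyran-5-carboxylate
Conditions: POBr3 (1.5 equiv), DMF (cat.), toluene, 90 °C; cold aq. NaHCO3 work-up, short silica plug
Reagents that add atoms: phosphorus oxybromide, O=P(Br)(Br)Br
Why: Deoxybromination of a vinylogous carboxylic acid, in which the 4-hydroxyl is turned into a dibromophosphate and displaced by bromide through addition–elimination at C4, as in the conversion of 4-hydroxy-2-pyrones and 4-hydroxycoumarins into their 4-bromo derivatives.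

Step 5
Reactants: 6 ethyl 3,4-dibromo-2-oxo-2H-pyran-5-carboxylate; 7 tris(trimethylsilyloxy)ethene
Product: 10 ethyl 2,3-dibromo-4,5-bis(trimethylsilyloxy)benzoate, via bridged lactone adduct 8 (not isolated), via tris(silyloxy)cyclohexadiene 9 (not isolated)
Conditions: 7 (2.5 equiv), acid-free 6, toluene, 100–110 °C, sealed tube, Ar; volatiles removed, crude used directly
Reagents that add atoms: none
Why: The electron-poor diene 6 (lactone, ester, two bromines) and the electron-rich alkene 7 should combine in an inverse-electron-demand Diels–Alder reaction in which the nucleophilic CH terminus of 7 bonds to pyrone C6 and the bis(silyloxy) carbon to pyrone C3, giving bridged lactone 8. Retro-[4+2] loss of CO2 from 8 gives diene 9, and 1,2-elimination of Me3SiOH across its C(OSiMe3)2–CH(OSiMe3) bond (ionisation to an O-silylated arenium ion, then loss of the adjacent proton) gives arene 10 without any redox step. The closest known reaction type is the thermal cycloaddition of 2-pyrone-5-carboxylates and bromo-2-pyrones with ketene acetals and 1,1,2-trialkoxyethenes followed by loss of CO2 and alcohol, of which dienophile class 7 is a new member. The benzene ring is closed by the intermolecular [4+2] event itself, the two new bonds (arene C3–C4 and C5–C6) forming in a concerted but asynchronous six-membered closure or through a short-lived zwitterion, and no stereocentre remains in 10. The step needs chemoselectivity for attack at C6 over addition–elimination at the C4 bromide, which the substrate secures because C6 is unsubstituted, β to the ester and vinylogous to the lactone carbonyl, whereas C4 is flanked by Br and CO2Et, and the absence of Lewis acid keeps the ionic displacement slow. Regiochemistry needs no control because either orientation of 7 leads to the same arene.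

Step 6
Reactants: 10 ethyl 2,3-dibromo-4,5-bis(trimethylsilyloxy)benzoate
Product: 11 ethyl 2,3-dibromo-4,5-dihydroxybenzoate
Conditions: 1 M aq. HCl, THF, 0 °C to rt
Reagents that add atoms: none
Why: Aryl trimethylsilyl ethers are hydrolysed by dilute acid, which should also complete the aromatisation of any residual 9 and leaves the ethyl ester untouched.

Step 7
Reactants: 11 ethyl 2,3-dibromo-4,5-dihydroxybenzoate
Product: 12 ethyl 2,3-dibromo-4,5-bis(tert-butyldimethylsilyloxy)benzoate
Conditions: TBSCl (2.6 equiv), imidazole (5 equiv), DMF, rt to 40 °C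
Reagents that add atoms: tert-butyldimethylsilyl chloride, CC(C)(C)[Si](C)(C)Cl
Why: Imidazole-promoted silylation of both phenols gives ethers that survive chromatography and hydride reduction yet can be removed by fluoride at the end.

Step 8
Reactants: 12 ethyl 2,3-dibromo-4,5-bis(tert-butyldimethylsilyloxy)benzoate
Product: 13 [2,3-dibromo-4,5-bis(tert-butyldimethylsilyloxy)phenyl]methanol
Conditions: i-Bu2AlH (2.5 equiv), CH2Cl2, −78 to 0 °C; aq. potassium sodium tartrate
Reagents that add atoms: none
Why: Reduction of the ester to the primary alcohol by two hydride transfers from i-Bu2AlH at low temperature leaves aryl bromides and aryl silyl ethers intact.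

Step 9
Reactants: 13 [2,3-dibromo-4,5-bis(tert-butyldimethylsilyloxy)phenyl]methanol (half of the material)
Product: 14 2,3-dibromo-4,5-bis(tert-butyldimethylsilyloxy)benzyl bromide
Conditions: CBr4 (1.3 equiv), PPh3 (1.3 equiv), CH2Cl2, 0 °C
Reagents that add atoms: carbon tetrabromide, BrC(Br)(Br)Br
Why: The Appel reaction turns the primary benzylic alcohol into the bromide under neutral conditions that the silyl ethers tolerate.

Step 10
Reactants: 13 [2,3-dibromo-4,5-bis(tert-butyldimethylsilyloxy)phenyl]methanol (second half); 14 2,3-dibromo-4,5-bis(tert-butyldimethylsilyloxy)benzyl bromide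
Product: 15 bis[2,3-dibromo-4,5-bis(tert-butyldimethylsilyloxy)benzyl] ether
Conditions: AgOTf (1.3 equiv), 2,6-di-tert-butyl-4-methylpyridine (1.5 equiv), 4 Å molecular sieves, CH2Cl2, −40 °C to rt, dark
Reagents that add atoms: none
Why: In this silver-promoted Williamson-type etherification, monovalent silver abstracts bromide from the para-silyloxy-stabilised benzylic bromide and the primary alcohol captures the electrophile while the hindered pyridine takes up TfOH, so the base-labile aryl silyl ethers never meet an alkoxide.

Step 11
Reactants: 15 bis[2,3-dibromo-4,5-bis(tert-butyldimethylsilyloxy)benzyl] ether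
Product: 16 bis(2,3-dibromo-4,5-dihydroxybenzyl) ether
Conditions: Bu4NF (4.4 equiv), AcOH (6 equiv), THF, 0 °C, Ar, degassed solvents; dilute acid work-up
Reagents that add atoms: none
Why: Fluoride cleaves the four aryl Si–O bonds, and the acetic acid buffer keeps the freed phenols protonated, so the para-hydroxybenzyl ether should not fragment through a quinone methide and the catechols should not air-oxidise.

**Compound list**

1 | diethyl 1,3-acetonedicarboxylate | CCOC(=O)CC(=O)CC(=O)OCC | starting material
2 | triethyl orthoformate | CCOC(OCC)OCC | starting material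
3 | diethyl 2-(ethoxymethylene)-3-oxopentanedioate | CCOC=C(C(=O)OCC)C(=O)CC(=O)OCC | intermediate
4 | ethyl 4-hydroxy-2-oxo-2H-pyran-5-carboxylate | O=C1OC=C(C(=O)OCC)C(O)=C1 | intermediate
5 | ethyl 3-bromo-4-hydroxy-2-oxo-2H-pyran-5-carboxylate | O=C1OC=C(C(=O)OCC)C(O)=C1Br | intermediate
6 | ethyl 3,4-dibromo-2-oxo-2H-pyran-5-carboxylate | O=C1OC=C(C(=O)OCC)C(Br)=C1Br | intermediate
7 | tris(trimethylsilyloxy)ethene | C[Si](C)(C)OC=C(O[Si](C)(C)C)O[Si](C)(C)C | starting material
8 | ethyl 4,5-dibromo-3-oxo-7,8,8-tris(trimethylsilyloxy)-2-oxabicyclo[2.2.2]oct-5-ene-6-carboxylate (bridged lactone adduct) | O=C1OC2C(C(=O)OCC)=C(Br)C1(Br)C(O[Si](C)(C)C)(O[Si](C)(C)C)C2O[Si](C)(C)C | intermediate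
9 | ethyl 5,6-dibromo-3,4,4-tris(trimethylsilyloxy)cyclohexa-1,5-diene-1-carboxylate | CCOC(=O)C1=CC(O[Si](C)(C)C)C(O[Si](C)(C)C)(O[Si](C)(C)C)C(Br)=C1Br | intermediate
10 | ethyl 2,3-dibromo-4,5-bis(trimethylsilyloxy)benzoate | CCOC(=O)c1cc(O[Si](C)(C)C)c(O[Si](C)(C)C)c(Br)c1Br | intermediate
11 | ethyl 2,3-dibromo-4,5-dihydroxybenzoate | CCOC(=O)c1cc(O)c(O)c(Br)c1Br | intermediate
12 | ethyl 2,3-dibromo-4,5-bis(tert-butyldimethylsilyloxy)benzoate | CCOC(=O)c1cc(O[Si](C)(C)C(C)(C)C)c(O[Si](C)(C)C(C)(C)C)c(Br)c1Br | intermediate
13 | [2,3-dibromo-4,5-bis(tert-butyldimethylsilyloxy)phenyl]methanol | OCc1cc(O[Si](C)(C)C(C)(C)C)c(O[Si](C)(C)C(C)(C)C)c(Br)c1Br | intermediate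
14 | 2,3-dibromo-4,5-bis(tert-butyldimethylsilyloxy)benzyl bromide | BrCc1cc(O[Si](C)(C)C(C)(C)C)c(O[Si](C)(C)C(C)(C)C)c(Br)c1Br | intermediate
15 | bis[2,3-dibromo-4,5-bis(tert-butyldimethylsilyloxy)benzyl] ether | CC(C)(C)[Si](C)(C)Oc1cc(COCc2cc(O[Si](C)(C)C(C)(C)C)c(O[Si](C)(C)C(C)(C)C)c(Br)c2Br)c(Br)c(Br)c1O[Si](C)(C)C(C)(C)C | intermediate
16 | bis(2,3-dibromo-4,5-dihydroxybenzyl) ether | Oc1cc(COCc2cc(O)c(O)c(Br)c2Br)c(Br)c(Br)c1O | target

**Step count and risk**

Total step count: 11. Longest linear sequence: 11 steps (1 to 16 through 14).

Steps most likely to fail: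

Step 5. After the first bond to C6 the zwitterion may collapse by silyl transfer to an open-chain conjugate adduct instead of closing the ring, or the ketene acetal may displace the C4 bromide by addition–elimination. The fallback sets out from pyrone 6 and replaces the silyl ketene acetal by its methyl analogue, 1,1,2-trimethoxyethene F1, a known ketene acetal that has to be prepared beforehand and carries no transferable silyl group. Heating 6 with F1 in toluene or mesitylene at 110–140 °C should give the bridged trimethoxy lactone F2, which loses CO2 to the trimethoxycyclohexadiene F3. F3 loses methanol to ethyl 2,3-dibromo-4,5-dimethoxybenzoate F4. Demethylation of F4 with BBr3 in CH2Cl2 at −78 to 0 °C and an ethanol quench should return the route at catechol ester 11.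

Step 4. The hindered, ester-chelated 4-hydroxyl may be phosphorylated without the phosphate being displaced by bromide, or hot HBr may open the lactone. The fallback sets out from 5 and separates activation from substitution. Tf2O and 2,6-lutidine in CH2Cl2 at −78 °C should give ethyl 3-bromo-2-oxo-4-(trifluoromethylsulfonyloxy)-2H-pyran-5-carboxylate F5. LiBr in acetone at rt should then exchange the vinylogous acyl triflate for bromide by addition–elimination at C4 and return the route at 6.

Step 10. The silver-generated benzylic electrophile may lose its para silyl group to a quinone methide and oligomerise, or it may alkylate C6–H of a second ring instead of the hydroxyl. The fallback sets out from alcohol 13 and avoids any benzylic halide. Oxidation of 13 with MnO2 in CH2Cl2 should give 2,3-dibromo-4,5-bis(tert-butyldimethylsilyloxy)benzaldehyde F6. Reductive homo-etherification of F6 with Et3SiH and catalytic Me3SiOTf in CH2Cl2 at −78 to 0 °C should return the route at 15, so the bromide 14 is not needed.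

**Further compounds**

F1 | step 5 | 1,1,2-trimethoxyethene | COC=C(OC)OC
F2 | step 5 | ethyl 4,5-dibromo-7,8,8-trimethoxy-3-oxo-2-oxabicyclo[2.2.2]oct-5-ene-6-carboxylate | O=C1OC2C(C(=O)OCC)=C(Br)C1(Br)C(OC)(OC)C2OC
F3 | step 5 | ethyl 5,6-dibromo-3,4,4-trimethoxycyclohexa-1,5-diene-1-carboxylate | CCOC(=O)C1=CC(OC)C(OC)(OC)C(Br)=C1Br
F4 | step 5 | ethyl 2,3-dibromo-4,5-dimethoxybenzoate | CCOC(=O)c1cc(OC)c(OC)c(Br)c1Br
F5 | step 4 | ethyl 3-bromo-2-oxo-4-(trifluoromethylsulfonyloxy)-2H-pyran-5-carboxylate | CCOC(=O)C1=COC(=O)C(Br)=C1OS(=O)(=O)C(F)(F)F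
F6 | step 10 | 2,3-dibromo-4,5-bis(tert-butyldimethylsilyloxy)benzaldehyde | O=Cc1cc(O[Si](C)(C)C(C)(C)C)c(O[Si](C)(C)C(C)(C)C)c(Br)c1Br
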